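The route rests on cutting unit 1 (the 8-linked flavone) at two neighbouring ring A atoms. These are C8, bonded to C2' of ring B of unit 2, and C8a, bonded to the pyranone oxygen. Because C2' lies ortho to C1', which carries C2 of unit 2, one arenesulfonate bearing an ortho ester can deliver oxygen, aryl group and carbonyl carbon together. Fluoride frees 3,5-bis(benzyloxy)benzyne from its ortho-silyl triflate. Sulfonate O-addition, aryl shift from sulfur to carbon with SO2 loss, and lactonisation should give a dibenzopyranone in one flask. Its carbonyl grows into unit 2 and its ring oxygen into unit 1.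

Key step: step 6

Remark: the target SMILES carries no stereodescriptor. The C8–C2' axis is therefore left unassigned, and no step has to control it.

Step 1
Reactants: 1 3,5-bis(benzyloxy)phenol
Product: 2 3,5-bis(benzyloxy)phenyl isopropylcarbamate
Conditions: i-PrNCO, Et3N (cat.), CH2Cl2, rt
Reagents that add atoms: isopropyl isocyanate CC(C)N=C=O
Why: Base-catalysed addition of the phenol to the isocyanate (carbamoylation) installs a secondary carbamate that is a strong ortho-directing group and can later be removed under mild base.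

Step 2
Reactants: 2 3,5-bis(benzyloxy)phenyl isopropylcarbamate
Product: 5 3,5-bis(benzyloxy)-2-(trimethylsilyl)phenyl isopropylcarbamate, via N-silyl carbamate 3 (not isolated), via bis-silyl carbamate 4 (not isolated)
Conditions: TBSOTf, TMEDA, Et2O, 0 °C → rt; n-BuLi, TMEDA, −78 °C; TMSCl, −78 °C → rt; aq. NaHSO4
Reagents that add atoms: chlorotrimethylsilane C[Si](C)(C)Cl; tert-butyldimethylsilyl triflate CC(C)(C)[Si](C)(C)OS(=O)(=O)C(F)(F)F (its silyl group stays only in 3 and 4)
Why: Directed ortho-metalation, in which transient N-silylation masks the N–H and the carbamate and the neighbouring benzyloxy oxygen jointly steer n-BuLi to the carbon between them (both such positions are equivalent) faster than benzylic deprotonation at −78 °C, so TMSCl silylates that carbon and the acidic work-up strips the labile N-silyl group.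

Step 3
Reactants: 5 3,5-bis(benzyloxy)-2-(trimethylsilyl)phenyl isopropylcarbamate
Product: 7 3,5-bis(benzyloxy)-2-(trimethylsilyl)phenyl trifluoromethanesulfonate, via silylphenol 6 (not isolated)
Conditions: DBU, Et2NH, MeCN, 40 °C; then PhNTf2, rt
Reagents that add atoms: N-phenylbis(trifluoromethanesulfonimide) O=S(=O)(N(c1ccccc1)S(=O)(=O)C(F)(F)F)C(F)(F)F
Why: E1cB cleavage of the N–H carbamate by DBU frees the phenoxide while diethylamine traps the isocyanate as a urea, and O-sulfonylation in the same flask avoids the protodesilylation that an acidic deprotection would risk.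

Step 4
Reactants: 8 methyl 2-amino-4-methoxybenzoate
Product: 10 methyl 2-(chlorosulfonyl)-4-methoxybenzoate, via diazonium chloride 9 (not isolated)
Conditions: NaNO2, conc. HCl, AcOH–H2O, −5 °C; then SO2, CuCl (cat.), AcOH, 0 °C → rt
Reagents that add atoms: sulfur dioxide O=S=O; hydrogen chloride Cl; sodium nitrite [Na+].[O-]N=O (its nitrogen stays only in 9)
Why: Diazotisation followed by Meerwein chlorosulfonylation, in which CuCl reduces the diazonium ion to the aryl radical that adds SO2 and picks up chlorine at the carbon that bore nitrogen, a routine conversion of anthranilate esters.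

Step 5
Reactants: 10 methyl 2-(chlorosulfonyl)-4-methoxybenzoate
Product: 11 potassium 5-methoxy-2-(methoxycarbonyl)benzenesulfonate
Conditions: KHCO3 (2 equiv), acetone–H2O, rt; recrystallisation (EtOH); toluene azeotrope, vacuum, 60 °C
Reagents that add atoms: water O; potassium hydrogencarbonate [K+].OC([O-])=O
Why: Hydrolysis of a sulfonyl chloride (substitution at sulfur) is much faster than saponification of a methyl benzoate at bicarbonate pH, so the ester should survive and rigorous drying gives a proton-free salt.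

Step 6
Reactants: 7 3,5-bis(benzyloxy)-2-(trimethylsilyl)phenyl trifluoromethanesulfonate; 11 potassium 5-methoxy-2-(methoxycarbonyl)benzenesulfonate
Product: 16 1,3-bis(benzyloxy)-9-methoxy-6H-benzo[c]chromen-6-one, via aryne 12 (not isolated), via aryl anion 13 (not isolated), via aryl sulfite 14 (not isolated), via biaryl phenoxide 15 (not isolated)
Conditions: KF, 18-crown-6, 4 Å MS, THF, rt → 50 °C; 7 added slowly to 11 (3 equiv)
Reagents that add atoms: none
Why: Proposed new method: fluoride attacks silicon in 7 and triflate departs to give aryne 12, whose triple bond is polarised by the flanking benzyloxy group so that the crown-freed sulfonate oxygen of 11 should bond to the remote carbon (future C8a) and leave the charge on C8, next to that benzyloxy group, in 13. Anion 13 may expel sulfonate again, which only regenerates 12 and 11, or attack the ipso carbon C2' through a five-membered spiro Meisenheimer array (C8, C8a, O, S, C2') whose charge is taken up by the ester on C1'; C–S cleavage to sulfite 14 and loss of SO2 to phenoxide 15 make this branch the irreversible drain. Phenoxide 15 closes the single new ring by 6-exo-trig addition–elimination at the methyl ester, and the methoxide released is buffered by SO2 as methyl sulfite, so it should neither consume aryne nor reopen 16. The closest known reaction types are the Truce–Smiles aryl shift in adducts of arynes with electron-poor arenesulfonamides (giving 2-aminobiaryls) and the O-arylation of oxygen nucleophiles by 3-alkoxyarynes, whereas a sulfonate oxygen as the entering group is untested. Two selectivities are required, the site of addition, secured by the benzyloxy group beside the triple bond, and attack at carbon in preference to sulfur (anionic thia-Fries shift), favoured by a five- over a four-membered transition state and by the ortho ester. THF is preferred to acetonitrile, which protonates aryl anions, potassium held in the crown avoids the acidic hydrogens of ammonium cations, slow addition of 7 to excess dry 11 keeps the weak nucleophile ahead of fluoride and of 15, and no stereocentre is formed.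

Step 7
Reactants: 16 1,3-bis(benzyloxy)-9-methoxy-6H-benzo[c]chromen-6-one
Product: 17 1,3-bis(benzyloxy)-4-iodo-9-methoxy-6H-benzo[c]chromen-6-one
Conditions: NIS (1.05 equiv), TFA (cat.), MeCN–CH2Cl2, 0 °C → rt, dark
Reagents that add atoms: N-iodosuccinimide O=C1CCC(=O)N1I
Why: Electrophilic aromatic iodination should touch only the trioxygenated ring, and there C4 (future C4a, para to the 1-benzyloxy group and flanked by the tied-back lactone oxygen) is more accessible than C2 between two benzyloxy groups, the same preference that 5,7-dialkoxycoumarins and 5,7-dialkoxyflavones show for C8.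

Step 8
Reactants: 17 1,3-bis(benzyloxy)-4-iodo-9-methoxy-6H-benzo[c]chromen-6-one
Product: 18 1,3-bis(benzyloxy)-4-(1-ethoxyvinyl)-9-methoxy-6H-benzo[c]chromen-6-one
Conditions: tributyl(1-ethoxyvinyl)stannane, PdCl2(PPh3)2 (5 mol%), toluene, 100 °C; chromatography on K2CO3-doped silica
Reagents that add atoms: tributyl(1-ethoxyvinyl)stannane CCCC[Sn](CCCC)(CCCC)C(=C)OCC
Why: Stille coupling (zerovalent palladium inserts into the C–I bond) brings in C4 and C3 of unit 1 as a base-stable enol ether, a masked acetyl group without acidic hydrogens, so no internal Baker–Venkataraman-type attack on the lactone can occur in step 10.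

Step 9
Reactants: 19 2',4',6'-trihydroxyacetophenone
Product: 20 1-[2,4-bis(benzyloxy)-6-hydroxyphenyl]ethanone
Conditions: BnBr (2.1 equiv), K2CO3 (2.2 equiv), acetone, reflux
Reagents that add atoms: benzyl bromide BrCc1ccccc1
Why: Williamson etherification stops at the bis-ether because the last hydroxyl is hydrogen-bonded to the ketone and is the least reactive of the three.

Step 10
Reactants: 18 1,3-bis(benzyloxy)-4-(1-ethoxyvinyl)-9-methoxy-6H-benzo[c]chromen-6-one; 20 1-[2,4-bis(benzyloxy)-6-hydroxyphenyl]ethanone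
Product: 23 2-{2-[3-acetyl-4,6-bis(benzyloxy)-2-hydroxyphenyl]-4-methoxyphenyl}-5,7-bis(benzyloxy)-4H-chromen-4-one, via enol ether diketone 21 (not isolated), via acetyl diketone 22 (not isolated)
Conditions: 20 (1.2 equiv), LiN(SiMe3)2 (4 equiv), THF, −78 → −10 °C; 18, −78 °C → rt; 1 M HCl, THF, rt; crude, p-TsOH·H2O (cat.), toluene, 80 °C
Reagents that add atoms: water O
Why: Crossed Claisen condensation of the lithium dianion of 20 with the aryl-ester carbonyl of the lactone is driven by deprotonation of the 1,3-diketone, dilute acid then unmasks the acetyl group, and the usual acid cyclodehydration of a 2-hydroxyaryl 1,3-diketone gives the γ-pyrone of unit 2 while the rival phenol at C8a is held in a hydrogen bond to the new acetyl group.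

Step 11
Reactants: 23 2-{2-[3-acetyl-4,6-bis(benzyloxy)-2-hydroxyphenyl]-4-methoxyphenyl}-5,7-bis(benzyloxy)-4H-chromen-4-one; 24 4-methoxybenzaldehyde
Product: 25 5,7-bis(benzyloxy)-2-(2-{4,6-bis(benzyloxy)-2-hydroxy-3-[(E)-3-(4-methoxyphenyl)prop-2-enoyl]phenyl}-4-methoxyphenyl)-4H-chromen-4-one
Conditions: KOH (excess), EtOH–THF, rt
Reagents that add atoms: none
Why: Claisen–Schmidt condensation, in which the acetyl group is the only enolisable ketone, 24 cannot enolise, E1cB dehydration gives the (E)-enone, and a hindered 5,7-dialkoxy-γ-pyrone should tolerate ethanolic KOH at room temperature.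

Step 12
Reactants: 25 5,7-bis(benzyloxy)-2-(2-{4,6-bis(benzyloxy)-2-hydroxy-3-[(E)-3-(4-methoxyphenyl)prop-2-enoyl]phenyl}-4-methoxyphenyl)-4H-chromen-4-one
Product: 26 5,7-bis(benzyloxy)-8-{2-[5,7-bis(benzyloxy)-4-oxo-4H-chromen-2-yl]-5-methoxyphenyl}-2-(4-methoxyphenyl)-4H-chromen-4-one
Conditions: I2 (0.2 equiv), DMSO, 120 °C
Reagents that add atoms: none
Why: Iodine-catalysed oxidative cyclisation of a 2'-hydroxychalcone with DMSO as terminal oxidant closes the pyranone of unit 1 through the only free phenol (C8a–OH), the oxygen on C5 still being benzylated, so no 6-aryl isomer can arise.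

Step 13
Reactants: 26 5,7-bis(benzyloxy)-8-{2-[5,7-bis(benzyloxy)-4-oxo-4H-chromen-2-yl]-5-methoxyphenyl}-2-(4-methoxyphenyl)-4H-chromen-4-one
Product: 27 5,7-dihydroxy-8-[2-(5,7-dihydroxy-4-oxo-4H-chromen-2-yl)-5-methoxyphenyl]-2-(4-methoxyphenyl)-4H-chromen-4-one (target)
Conditions: H2 (1 atm), Pd/C (10 wt%), THF–MeOH, rt
Reagents that add atoms: none
Why: Catalytic hydrogenolysis cleaves the four aryl benzyl ethers, whereas the two aryl methyl ethers are inert and the flavone C2=C3 bonds are reduced far more slowly.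

Compound list
1 | 3,5-bis(benzyloxy)phenol | Oc1cc(OCc2ccccc2)cc(OCc2ccccc2)c1 | starting material
2 | 3,5-bis(benzyloxy)phenyl isopropylcarbamate | CC(C)NC(=O)Oc1cc(OCc2ccccc2)cc(OCc2ccccc2)c1 | intermediate
3 | 3,5-bis(benzyloxy)phenyl N-(tert-butyldimethylsilyl)-N-isopropylcarbamate | CC(C)N([Si](C)(C)C(C)(C)C)C(=O)Oc1cc(OCc2ccccc2)cc(OCc2ccccc2)c1 | intermediate
4 | 3,5-bis(benzyloxy)-2-(trimethylsilyl)phenyl N-(tert-butyldimethylsilyl)-N-isopropylcarbamate | CC(C)N([Si](C)(C)C(C)(C)C)C(=O)Oc1cc(OCc2ccccc2)cc(OCc2ccccc2)c1[Si](C)(C)C | intermediate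
5 | 3,5-bis(benzyloxy)-2-(trimethylsilyl)phenyl isopropylcarbamate | CC(C)NC(=O)Oc1cc(OCc2ccccc2)cc(OCc2ccccc2)c1[Si](C)(C)C | intermediate
6 | 3,5-bis(benzyloxy)-2-(trimethylsilyl)phenol | Oc1cc(OCc2ccccc2)cc(OCc2ccccc2)c1[Si](C)(C)C | intermediate
7 | 3,5-bis(benzyloxy)-2-(trimethylsilyl)phenyl trifluoromethanesulfonate | C[Si](C)(C)c1c(OCc2ccccc2)cc(OCc2ccccc2)cc1OS(=O)(=O)C(F)(F)F | intermediate
8 | methyl 2-amino-4-methoxybenzoate | COC(=O)c1ccc(OC)cc1N | starting material
9 | 5-methoxy-2-(methoxycarbonyl)benzenediazonium chloride | COC(=O)c1ccc(OC)cc1[N+]#N.[Cl-] | intermediate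
10 | methyl 2-(chlorosulfonyl)-4-methoxybenzoate | COC(=O)c1ccc(OC)cc1S(=O)(=O)Cl | intermediate
11 | potassium 5-methoxy-2-(methoxycarbonyl)benzenesulfonate | COC(=O)c1ccc(OC)cc1S(=O)(=O)[O-].[K+] | intermediate
12 | 3,5-bis(benzyloxy)benzyne (3,5-bis(benzyloxy)-1,2-didehydrobenzene) | C1#CC(OCc2ccccc2)=CC(OCc2ccccc2)=C1 | intermediate
13 | potassium salt of the C8 aryl anion, 2,4-bis(benzyloxy)-6-{[5-methoxy-2-(methoxycarbonyl)phenyl]sulfonyloxy}phenide | COC(=O)c1ccc(OC)cc1S(=O)(=O)Oc1cc(OCc2ccccc2)cc(OCc2ccccc2)[c-]1.[K+] | intermediate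
14 | potassium 3,5-bis(benzyloxy)-2-[5-methoxy-2-(methoxycarbonyl)phenyl]phenyl sulfite | COC(=O)c1ccc(OC)cc1-c1c(OS(=O)[O-])cc(OCc2ccccc2)cc1OCc1ccccc1.[K+] | intermediate
15 | potassium 3,5-bis(benzyloxy)-2-[5-methoxy-2-(methoxycarbonyl)phenyl]phenolate | COC(=O)c1ccc(OC)cc1-c1c([O-])cc(OCc2ccccc2)cc1OCc1ccccc1.[K+] | intermediate
16 | 1,3-bis(benzyloxy)-9-methoxy-6H-benzo[c]chromen-6-one | COc1ccc2c(c1)-c1c(OCc3ccccc3)cc(OCc3ccccc3)cc1OC2=O | intermediate
17 | 1,3-bis(benzyloxy)-4-iodo-9-methoxy-6H-benzo[c]chromen-6-one | COc1ccc2c(c1)-c1c(OCc3ccccc3)cc(OCc3ccccc3)c(I)c1OC2=O | intermediate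
18 | 1,3-bis(benzyloxy)-4-(1-ethoxyvinyl)-9-methoxy-6H-benzo[c]chromen-6-one | COc1ccc2c(c1)-c1c(OCc3ccccc3)cc(OCc3ccccc3)c(C(=C)OCC)c1OC2=O | intermediate
19 | 2',4',6'-trihydroxyacetophenone | CC(=O)c1c(O)cc(O)cc1O | starting material
20 | 1-[2,4-bis(benzyloxy)-6-hydroxyphenyl]ethanone | CC(=O)c1c(O)cc(OCc2ccccc2)cc1OCc1ccccc1 | intermediate
21 | 1-[2,4-bis(benzyloxy)-6-hydroxyphenyl]-3-{2-[4,6-bis(benzyloxy)-3-(1-ethoxyvinyl)-2-hydroxyphenyl]-4-methoxyphenyl}propane-1,3-dione | CCOC(=C)c1c(O)c(-c2cc(OC)ccc2C(=O)CC(=O)c2c(O)cc(OCc3ccccc3)cc2OCc2ccccc2)c(OCc2ccccc2)cc1OCc1ccccc1 | intermediate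
22 | 1-{2-[3-acetyl-4,6-bis(benzyloxy)-2-hydroxyphenyl]-4-methoxyphenyl}-3-[2,4-bis(benzyloxy)-6-hydroxyphenyl]propane-1,3-dione | CC(=O)c1c(O)c(-c2cc(OC)ccc2C(=O)CC(=O)c2c(O)cc(OCc3ccccc3)cc2OCc2ccccc2)c(OCc2ccccc2)cc1OCc1ccccc1 | intermediate
23 | 2-{2-[3-acetyl-4,6-bis(benzyloxy)-2-hydroxyphenyl]-4-methoxyphenyl}-5,7-bis(benzyloxy)-4H-chromen-4-one | CC(=O)c1c(O)c(-c2cc(OC)ccc2-c2cc(=O)c3c(OCc4ccccc4)cc(OCc4ccccc4)cc3o2)c(OCc2ccccc2)cc1OCc1ccccc1 | intermediate
24 | 4-methoxybenzaldehyde | COc1ccc(C=O)cc1 | starting material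
25 | 5,7-bis(benzyloxy)-2-(2-{4,6-bis(benzyloxy)-2-hydroxy-3-[(E)-3-(4-methoxyphenyl)prop-2-enoyl]phenyl}-4-methoxyphenyl)-4H-chromen-4-one | COc1ccc(/C=C/C(=O)c2c(O)c(-c3cc(OC)ccc3-c3cc(=O)c4c(OCc5ccccc5)cc(OCc5ccccc5)cc4o3)c(OCc3ccccc3)cc2OCc2ccccc2)cc1 | intermediate
26 | 5,7-bis(benzyloxy)-8-{2-[5,7-bis(benzyloxy)-4-oxo-4H-chromen-2-yl]-5-methoxyphenyl}-2-(4-methoxyphenyl)-4H-chromen-4-one | COc1ccc(-c2cc(=O)c3c(OCc4ccccc4)cc(OCc4ccccc4)c(-c4cc(OC)ccc4-c4cc(=O)c5c(OCc6ccccc6)cc(OCc6ccccc6)cc5o4)c3o2)cc1 | intermediate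
27 | 5,7-dihydroxy-8-[2-(5,7-dihydroxy-4-oxo-4H-chromen-2-yl)-5-methoxyphenyl]-2-(4-methoxyphenyl)-4H-chromen-4-one | COc1ccc(-c2cc(=O)c3c(O)cc(O)c(-c4cc(OC)ccc4-c4cc(=O)c5c(O)cc(O)cc5o4)c3o2)cc1 | target

Total step count: 13.
Longest linear sequence: 10 steps (1, 2, 3, 6, 7, 8, 10, 11, 12, 13).

Steps most likely to fail

Step 6.
- What may go wrong: loss of sulfonate from the carbanion may outrun the aryl shift. The aryne would then drain into fluoride addition, arylation of the phenoxide or self-reaction. Migration of the sulfonyl group to carbon and protonation by residual moisture are further leaks.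
- Fallback (known chemistry): setting out from 1, esterification with commercial 2-bromo-4-methoxybenzoic acid (EDC, DMAP, CH2Cl2) would give 3,5-bis(benzyloxy)phenyl 2-bromo-4-methoxybenzoate F1. Intramolecular direct arylation (Pd(OAc)2, PCy3·HBF4, K2CO3, DMA, 120 °C) then closes the same six-membered lactone. The two ortho positions of the phenol ring are equivalent, so only one product is possible, and the route is rejoined at 16.

Step 10.
- What may go wrong: the hindered dianion may be acylated incompletely. During the acid stage the C8a phenol may close onto the ring B carbonyl, or retro-Claisen cleavage may lead back to the lactone.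
- Fallback: the order of pyranone construction is reversed, so that C8a–O is locked into unit 1 before any diketone exists.
  - Setting out from 18, Me(MeO)NH·HCl and AlMe3 (CH2Cl2, 0 °C → rt) open the lactone to 2-[4,6-bis(benzyloxy)-3-(1-ethoxyvinyl)-2-hydroxyphenyl]-N,4-dimethoxy-N-methylbenzamide F2.
  - Dilute HCl converts this into 2-[3-acetyl-4,6-bis(benzyloxy)-2-hydroxyphenyl]-N,4-dimethoxy-N-methylbenzamide F3.
  - Claisen–Schmidt condensation with 24 gives 2-{4,6-bis(benzyloxy)-2-hydroxy-3-[(E)-3-(4-methoxyphenyl)prop-2-enoyl]phenyl}-N,4-dimethoxy-N-methylbenzamide F4.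
  - I2 in DMSO closes it to 2-[5,7-bis(benzyloxy)-2-(4-methoxyphenyl)-4-oxo-4H-chromen-8-yl]-N,4-dimethoxy-N-methylbenzamide F5.
  - Acylation of the LiN(SiMe3)2-derived dianion of 20 by this Weinreb amide gives 1-[2,4-bis(benzyloxy)-6-hydroxyphenyl]-3-{2-[5,7-bis(benzyloxy)-2-(4-methoxyphenyl)-4-oxo-4H-chromen-8-yl]-4-methoxyphenyl}propane-1,3-dione F6. Its only free phenol cyclodehydrates under p-TsOH, and the route is rejoined at 26.

Step 7.
- What may go wrong: positional selectivity between the two free positions of the trioxygenated ring may be poor, or a second iodination may occur.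
- Fallback: halogenation is abandoned, and the carbon on C4a is introduced later by a reaction that is ortho-specific for a free phenol.
  - Setting out from 16, condensation with the dianion of 20 gives 1-[2,4-bis(benzyloxy)-6-hydroxyphenyl]-3-{2-[2,4-bis(benzyloxy)-6-hydroxyphenyl]-4-methoxyphenyl}propane-1,3-dione F7.
  - Acid cyclodehydration gives 5,7-bis(benzyloxy)-2-{2-[2,4-bis(benzyloxy)-6-hydroxyphenyl]-4-methoxyphenyl}-4H-chromen-4-one F8.
  - Casnati–Skattebøl formylation (MgCl2, Et3N, paraformaldehyde, MeCN, reflux) can reach only the carbon next to the magnesium phenoxide. It gives 4,6-bis(benzyloxy)-3-{2-[5,7-bis(benzyloxy)-4-oxo-4H-chromen-2-yl]-5-methoxyphenyl}-2-hydroxybenzaldehyde F9.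
  - MeMgBr (THF, −78 °C) adds to the aldehyde in preference to the vinylogous ester carbonyl, giving racemic 5,7-bis(benzyloxy)-2-{2-[4,6-bis(benzyloxy)-2-hydroxy-3-(1-hydroxyethyl)phenyl]-4-methoxyphenyl}-4H-chromen-4-one F10.
  - MnO2 oxidation of the benzylic alcohol rejoins the route at 23.

Further compounds
F1 | step 6 | 3,5-bis(benzyloxy)phenyl 2-bromo-4-methoxybenzoate | COc1ccc(C(=O)Oc2cc(OCc3ccccc3)cc(OCc3ccccc3)c2)c(Br)c1
F2 | step 10 | 2-[4,6-bis(benzyloxy)-3-(1-ethoxyvinyl)-2-hydroxyphenyl]-N,4-dimethoxy-N-methylbenzamide | CCOC(=C)c1c(O)c(-c2cc(OC)ccc2C(=O)N(C)OC)c(OCc2ccccc2)cc1OCc1ccccc1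
F3 | step 10 | 2-[3-acetyl-4,6-bis(benzyloxy)-2-hydroxyphenyl]-N,4-dimethoxy-N-methylbenzamide | CC(=O)c1c(O)c(-c2cc(OC)ccc2C(=O)N(C)OC)c(OCc2ccccc2)cc1OCc1ccccc1
F4 | step 10 | 2-{4,6-bis(benzyloxy)-2-hydroxy-3-[(E)-3-(4-methoxyphenyl)prop-2-enoyl]phenyl}-N,4-dimethoxy-N-methylbenzamide | COc1ccc(/C=C/C(=O)c2c(O)c(-c3cc(OC)ccc3C(=O)N(C)OC)c(OCc3ccccc3)cc2OCc2ccccc2)cc1
F5 | step 10 | 2-[5,7-bis(benzyloxy)-2-(4-methoxyphenyl)-4-oxo-4H-chromen-8-yl]-N,4-dimethoxy-N-methylbenzamide | COc1ccc(-c2cc(=O)c3c(OCc4ccccc4)cc(OCc4ccccc4)c(-c4cc(OC)ccc4C(=O)N(C)OC)c3o2)cc1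
F6 | step 10 | 1-[2,4-bis(benzyloxy)-6-hydroxyphenyl]-3-{2-[5,7-bis(benzyloxy)-2-(4-methoxyphenyl)-4-oxo-4H-chromen-8-yl]-4-methoxyphenyl}propane-1,3-dione | COc1ccc(-c2cc(=O)c3c(OCc4ccccc4)cc(OCc4ccccc4)c(-c4cc(OC)ccc4C(=O)CC(=O)c4c(O)cc(OCc5ccccc5)cc4OCc4ccccc4)c3o2)cc1
F7 | step 7 | 1-[2,4-bis(benzyloxy)-6-hydroxyphenyl]-3-{2-[2,4-bis(benzyloxy)-6-hydroxyphenyl]-4-methoxyphenyl}propane-1,3-dione | COc1ccc(C(=O)CC(=O)c2c(O)cc(OCc3ccccc3)cc2OCc2ccccc2)c(-c2c(O)cc(OCc3ccccc3)cc2OCc2ccccc2)c1
F8 | step 7 | 5,7-bis(benzyloxy)-2-{2-[2,4-bis(benzyloxy)-6-hydroxyphenyl]-4-methoxyphenyl}-4H-chromen-4-one | COc1ccc(-c2cc(=O)c3c(OCc4ccccc4)cc(OCc4ccccc4)cc3o2)c(-c2c(O)cc(OCc3ccccc3)cc2OCc2ccccc2)c1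
F9 | step 7 | 4,6-bis(benzyloxy)-3-{2-[5,7-bis(benzyloxy)-4-oxo-4H-chromen-2-yl]-5-methoxyphenyl}-2-hydroxybenzaldehyde | O=Cc1c(O)c(-c2cc(OC)ccc2-c2cc(=O)c3c(OCc4ccccc4)cc(OCc4ccccc4)cc3o2)c(OCc2ccccc2)cc1OCc1ccccc1
F10 | step 7 | 5,7-bis(benzyloxy)-2-{2-[4,6-bis(benzyloxy)-2-hydroxy-3-(1-hydroxyethyl)phenyl]-4-methoxyphenyl}-4H-chromen-4-one (racemic) | CC(O)c1c(O)c(-c2cc(OC)ccc2-c2cc(=O)c3c(OCc4ccccc4)cc(OCc4ccccc4)cc3o2)c(OCc2ccccc2)cc1OCc1ccccc1
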